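**Plan**
- Retrosynthesis: the cinnamate ester C–O bond is cut first. Then, in one stroke, the C3=C4 and C5–C6 bonds of the dihydropyranone (O1, C2=O, C3=C4, C5, C6) are cut. Then the C6–C1' bond (glycolate aldol) and the bond from the ketone carbon to the cyclopropane follow.
- Enabling feature: ring oxygen O1 ties C6 to the C2 carbonyl, so a glyoxylate ester on that oxygen holds the future C3 as an aldehyde within six-ring reach of C4. C6 is an O-substituted carbon, so its radical is available by decarboxylation. C4–C5 come from vinyltriphenylphosphonium, whose radical adduct becomes a ylide.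
- Forward: the cyclopropane is made first, then the chain is joined at the ketone (cyclopropyllithium plus lactate Weinreb amide) and at C1' (Evans glycolate aldol). The lactone ring closes in the key step and the Z-cinnamate goes on last.
- Stereochemistry: the lactate carbon comes from ethyl (S)-lactate, both cyclopropane carbons from the chiral dioxaborolane ligand, C1' from the oxazolidinone auxiliary, and C6 from 1,2-induction in the radical addition. The ring olefin is cis by ring size and the cinnamate is Z by Lindlar semi-hydrogenation.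
- Helpers: the carboxyl group leaves as CO2 in the key step, the acrylate is cut to the glyoxylate tether, and the TES and TBS ethers are removed in steps 13 and 16.

Key step: step 12

Remark: acid 18 is written as the free aldehyde although it may rest partly as hydrate or cyclic hemiacylal, forms that should reopen under the basic conditions of step 12; imide 9 is taken as purchasable.

**Step 1**
Reactants: 1 (E)-3-(tributylstannyl)prop-2-en-1-ol
Product: 2 [(1R,2S)-2-(tributylstannyl)cyclopropyl]methanol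
Conditions: Et2Zn, CH2I2, DME (gives Zn(CH2I)2·DME), (4R,5R)-2-butyl-N,N,N',N'-tetramethyl-1,3,2-dioxaborolane-4,5-dicarboxamide (1.2 equiv), CH2Cl2, −10 °C to rt
Reagents that add atoms: diiodomethane (ICI)
Why: Charette asymmetric Simmons–Smith cyclopropanation, in which the zinc alkoxide of the allylic alcohol binds the chiral dioxaborolane and CH2 is delivered stereospecifically to one face of the E-olefin, so the trans ring and both ring stereocentres should come from the ligand.

**Step 2**
Reactants: 3 ethyl (S)-lactate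
Product: 4 (S)-2-hydroxy-N-methoxy-N-methylpropanamide
Conditions: MeNH(OMe)·HCl, i-PrMgCl, THF, −20 °C to 0 °C
Reagents that add atoms: N,O-dimethylhydroxylamine hydrochloride (CNOC.Cl)
Why: Weinreb amide formation by aminolysis of the ester with the magnesium amide, which should leave the lactate stereocentre untouched.

**Step 3**
Reactants: 4 (S)-2-hydroxy-N-methoxy-N-methylpropanamide
Product: 5 (S)-N-methoxy-N-methyl-2-(triethylsilyloxy)propanamide
Conditions: Et3SiCl, imidazole, CH2Cl2, 0 °C to rt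
Reagents that add atoms: chlorotriethylsilane (CC[Si](Cl)(CC)CC)
Why: standard silylation of a secondary alcohol, with the triethylsilyl group chosen because it can later be removed in the presence of a TBS ether.

**Step 4**
Reactants: 2 [(1R,2S)-2-(tributylstannyl)cyclopropyl]methanol; 5 (S)-N-methoxy-N-methyl-2-(triethylsilyloxy)propanamide
Product: 7 (2S)-1-[(1S,2S)-2-(hydroxymethyl)cyclopropyl]-2-(triethylsilyloxy)propan-1-one, via dilithiated cyclopropylmethoxide 6 (not isolated)
Conditions: n-BuLi (2.2 equiv), THF, −78 °C to 0 °C; then 5, −78 °C to −20 °C; aq NH4Cl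
Reagents that add atoms: none
Why: tin–lithium exchange with retention should give a configurationally stable cyclopropyllithium, and its addition to the Weinreb amide (Weinreb ketone synthesis) stops at the chelated tetrahedral intermediate, so the ketone appears only on work-up.

**Step 5**
Reactants: 7 (2S)-1-[(1S,2S)-2-(hydroxymethyl)cyclopropyl]-2-(triethylsilyloxy)propan-1-one
Product: 8 (1S,2S)-2-[(2S)-2-(triethylsilyloxy)propanoyl]cyclopropane-1-carbaldehyde
Conditions: Dess–Martin periodinane, CH2Cl2, 0 °C to rt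
Reagents that add atoms: none
Why: Dess–Martin oxidation of the primary alcohol under near-neutral conditions, which should not epimerise the cyclopropane or the α-silyloxy ketone.

**Step 6**
Reactants: 8 (1S,2S)-2-[(2S)-2-(triethylsilyloxy)propanoyl]cyclopropane-1-carbaldehyde; 9 (4R)-4-benzyl-3-[2-(benzyloxy)acetyl]-1,3-oxazolidin-2-one
Product: 11 (4R)-4-benzyl-3-[(2R,3S)-2-(benzyloxy)-3-hydroxy-3-{(1S,2S)-2-[(2S)-2-(triethylsilyloxy)propanoyl]cyclopropyl}propanoyl]-1,3-oxazolidin-2-one, via dibutylboron Z-enolate 10 (not isolated)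
Conditions: 9, Bu2BOTf, Et3N, CH2Cl2, −78 °C to 0 °C; then 8, −78 °C to 0 °C; pH 7 buffer, MeOH, H2O2, 0 °C
Reagents that add atoms: none
Why: Evans syn glycolate aldol through a chair-like Zimmerman–Traxler transition state, in which the (R)-benzyl auxiliary shields one enolate face and so should fix C1' as S under reagent control, while only the aldehyde and not the ketone is attacked; the benzyloxy-bearing centre formed at the same time is erased in step 12.

**Step 7**
Reactants: 11 (4R)-4-benzyl-3-[(2R,3S)-2-(benzyloxy)-3-hydroxy-3-{(1S,2S)-2-[(2S)-2-(triethylsilyloxy)propanoyl]cyclopropyl}propanoyl]-1,3-oxazolidin-2-one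
Product: 12 (4R)-4-benzyl-3-[(2R,3S)-2-(benzyloxy)-3-(tert-butyldimethylsilyloxy)-3-{(1S,2S)-2-[(2S)-2-(triethylsilyloxy)propanoyl]cyclopropyl}propanoyl]-1,3-oxazolidin-2-one
Conditions: TBSOTf, 2,6-lutidine, CH2Cl2, −78 °C to 0 °C
Reagents that add atoms: tert-butyldimethylsilyl triflate (CC(C)(C)[Si](C)(C)OS(=O)(=O)C(F)(F)F)
Why: silylation of the hindered secondary alcohol with a silyl triflate and a non-nucleophilic base, conditions under which the ketone should not be converted into its enol ether.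

**Step 8**
Reactants: 12 (4R)-4-benzyl-3-[(2R,3S)-2-(benzyloxy)-3-(tert-butyldimethylsilyloxy)-3-{(1S,2S)-2-[(2S)-2-(triethylsilyloxy)propanoyl]cyclopropyl}propanoyl]-1,3-oxazolidin-2-one
Product: 14 (2R,3S)-2-(benzyloxy)-3-(tert-butyldimethylsilyloxy)-3-{(1S,2S)-2-[(2S)-2-(triethylsilyloxy)propanoyl]cyclopropyl}propanoic acid, via peroxy acid 13 (not isolated)
Conditions: LiOH, H2O2, THF–H2O, 0 °C; then aq Na2SO3; then 1 M HCl to pH 4
Reagents that add atoms: hydrogen peroxide (OO)
Why: hydroperoxide cleavage of the N-acyl oxazolidinone at the exocyclic carbonyl, after which sulfite reduces the peroxy acid to the acid; the silyl ethers and the ketone should survive at 0 °C.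

**Step 9**
Reactants: 14 (2R,3S)-2-(benzyloxy)-3-(tert-butyldimethylsilyloxy)-3-{(1S,2S)-2-[(2S)-2-(triethylsilyloxy)propanoyl]cyclopropyl}propanoic acid
Product: 15 (2R,3S)-3-(tert-butyldimethylsilyloxy)-2-hydroxy-3-{(1S,2S)-2-[(2S)-2-(triethylsilyloxy)propanoyl]cyclopropyl}propanoic acid
Conditions: H2 (1 atm), 10% Pd/C, EtOAc, rt
Reagents that add atoms: none
Why: hydrogenolysis of the benzyl ether, run in ethyl acetate at ambient pressure so that the triethylsilyl ether and the cyclopropyl ketone should remain intact.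

**Step 10**
Reactants: 15 (2R,3S)-3-(tert-butyldimethylsilyloxy)-2-hydroxy-3-{(1S,2S)-2-[(2S)-2-(triethylsilyloxy)propanoyl]cyclopropyl}propanoic acid
Product: 16 (2R,3S)-2-(acryloyloxy)-3-(tert-butyldimethylsilyloxy)-3-{(1S,2S)-2-[(2S)-2-(triethylsilyloxy)propanoyl]cyclopropyl}propanoic acid
Conditions: acryloyl chloride (2.2 equiv), i-Pr2NEt, CH2Cl2, −20 °C to 0 °C; then aq NaHCO3–THF (hydrolysis of any mixed anhydride)
Reagents that add atoms: acryloyl chloride (C=CC(=O)Cl)
Why: O-acylation of the α-hydroxy acid with an acid chloride, the only free hydroxyl group in the molecule being the one that must carry the tether.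

**Step 11**
Reactants: 16 (2R,3S)-2-(acryloyloxy)-3-(tert-butyldimethylsilyloxy)-3-{(1S,2S)-2-[(2S)-2-(triethylsilyloxy)propanoyl]cyclopropyl}propanoic acid
Product: 18 (2R,3S)-3-(tert-butyldimethylsilyloxy)-2-(2-oxoacetoxy)-3-{(1S,2S)-2-[(2S)-2-(triethylsilyloxy)propanoyl]cyclopropyl}propanoic acid, via secondary ozonide 17 (not isolated)
Conditions: O3, CH2Cl2, −78 °C; then Me2S, −78 °C to rt; azeotropic drying with toluene, used crude
Reagents that add atoms: ozone ([O-][O+]=O)
Why: ozonolysis of the terminal acrylate olefin with reductive work-up should give the glyoxylate ester, since the molecule holds no other olefin or readily oxidised group at this stage.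

**Step 12**
Reactants: 18 (2R,3S)-3-(tert-butyldimethylsilyloxy)-2-(2-oxoacetoxy)-3-{(1S,2S)-2-[(2S)-2-(triethylsilyloxy)propanoyl]cyclopropyl}propanoic acid; 19 vinyltriphenylphosphonium bromide
Product: 23 (6R)-6-[(S)-(tert-butyldimethylsilyloxy){(1S,2S)-2-[(2S)-2-(triethylsilyloxy)propanoyl]cyclopropyl}methyl]-5,6-dihydro-2H-pyran-2-one, via α-acyloxyalkyl radical 20 (not isolated), via α-phosphonio radical 21 (not isolated), via phosphonium ylide 22 (not isolated)
Conditions: 19 (2 equiv), 4CzIPN (2 mol %), Cs2CO3 (1.5 equiv), 4 Å molecular sieves, DMSO (0.02 M), blue LEDs (450 nm), rt, argon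
Reagents that add atoms: none
Why: Proposed new method: the excited photocatalyst should oxidise the caesium carboxylate of 18, loss of CO2 gives the nucleophilic radical 20 at C6, this adds to the terminal carbon of the electron-poor vinylphosphonium 19 to form the C5–C6 bond, and the reduced photocatalyst reduces the adduct radical 21 to the ylide 22, so the cycle is redox-neutral (radical–polar crossover). The ylide carbon C4 then attacks the tethered glyoxylate aldehyde and the six-membered lactone ring (C6–C5–C4=C3–C2–O1) closes by intramolecular Wittig olefination at C3=C4, a ring size that allows only the cis olefin. The closest known reaction types are the photoredox three-component olefination of a carboxylic acid, a vinylphosphonium salt and an aldehyde, and the Schweizer annulation, in which a nucleophile adds to a vinylphosphonium salt and the resulting ylide closes a ring; the tethered, lactone-forming radical variant is not known. The new stereocentre C6 is set in the radical addition by 1,2-induction from the silyloxy-bearing C1': in the conformer with the C6–O and C1'–O bonds antiperiplanar the alkene should approach opposite to the cyclopropyl group, which gives the anti (6R) isomer. The step needs this facial selectivity, chemoselectivity of the ylide for the aldehyde over the ketone (secured by the higher electrophilicity of the glyoxylate and the six-membered closure) and a polarity match between radical and acceptor (secured by the oxygen on C6 and the cationic phosphonium).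

**Step 13**
Reactants: 23 (6R)-6-[(S)-(tert-butyldimethylsilyloxy){(1S,2S)-2-[(2S)-2-(triethylsilyloxy)propanoyl]cyclopropyl}methyl]-5,6-dihydro-2H-pyran-2-one
Product: 24 (6R)-6-[(S)-(tert-butyldimethylsilyloxy){(1S,2S)-2-[(2S)-2-hydroxypropanoyl]cyclopropyl}methyl]-5,6-dihydro-2H-pyran-2-one
Conditions: AcOH–THF–H2O, 0 °C to rt
Reagents that add atoms: none
Why: selective acid hydrolysis of the triethylsilyl ether, which should be cleaved much faster than the hindered secondary TBS ether, while the lactone tolerates weak aqueous acid.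

**Step 14**
Reactants: 25 3-(4-methoxyphenyl)prop-2-ynoic acid
Product: 26 (2Z)-3-(4-methoxyphenyl)prop-2-enoic acid
Conditions: H2 (1 atm), Pd/CaCO3 poisoned with Pb(OAc)2 (Lindlar catalyst), quinoline, EtOAc, rt
Reagents that add atoms: none
Why: Lindlar semi-hydrogenation adds H2 syn to the alkyne on the poisoned palladium surface, so the Z-olefin should be formed.

**Step 15**
Reactants: 24 (6R)-6-[(S)-(tert-butyldimethylsilyloxy){(1S,2S)-2-[(2S)-2-hydroxypropanoyl]cyclopropyl}methyl]-5,6-dihydro-2H-pyran-2-one; 26 (2Z)-3-(4-methoxyphenyl)prop-2-enoic acid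
Product: 27 (2S)-1-{(1S,2S)-2-[(S)-(tert-butyldimethylsilyloxy)((2R)-6-oxo-3,6-dihydro-2H-pyran-2-yl)methyl]cyclopropyl}-1-oxopropan-2-yl (2Z)-3-(4-methoxyphenyl)prop-2-enoate
Conditions: DCC, DMAP (0.1 equiv), CH2Cl2, −10 °C to 0 °C
Reagents that add atoms: none
Why: Steglich esterification of the only free hydroxyl group, run cold and with little DMAP so that the Z-olefin and the centre next to the ketone should be preserved.

**Step 16**
Reactants: 27 (2S)-1-{(1S,2S)-2-[(S)-(tert-butyldimethylsilyloxy)((2R)-6-oxo-3,6-dihydro-2H-pyran-2-yl)methyl]cyclopropyl}-1-oxopropan-2-yl (2Z)-3-(4-methoxyphenyl)prop-2-enoate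
Product: 28 Brevipolide I
Conditions: HF·pyridine, pyridine, THF, 0 °C to rt
Reagents that add atoms: none
Why: fluoride-mediated cleavage of the silyl ether under buffered conditions, which the unsaturated lactone, the α-acyloxy ketone and the Z-cinnamate should tolerate.

**Compound list**
1 | (E)-3-(tributylstannyl)prop-2-en-1-ol | CCCC[Sn](CCCC)(CCCC)/C=C/CO | starting material
2 | [(1R,2S)-2-(tributylstannyl)cyclopropyl]methanol | CCCC[Sn](CCCC)(CCCC)[C@H]1C[C@@H]1CO | intermediate
3 | ethyl (S)-lactate | CCOC(=O)[C@H](C)O | starting material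
4 | (S)-2-hydroxy-N-methoxy-N-methylpropanamide | C[C@H](O)C(=O)N(C)OC | intermediate
5 | (S)-N-methoxy-N-methyl-2-(triethylsilyloxy)propanamide | CC[Si](CC)(CC)O[C@@H](C)C(=O)N(C)OC | intermediate
6 | dilithiated cyclopropylmethoxide from 2 (lithium alkoxide, C–Li in place of C–Sn, configuration retained) | [Li][C@H]1C[C@@H]1CO[Li] | intermediate
7 | (2S)-1-[(1S,2S)-2-(hydroxymethyl)cyclopropyl]-2-(triethylsilyloxy)propan-1-one | CC[Si](CC)(CC)O[C@@H](C)C(=O)[C@H]1C[C@@H]1CO | intermediate
8 | (1S,2S)-2-[(2S)-2-(triethylsilyloxy)propanoyl]cyclopropane-1-carbaldehyde | CC[Si](CC)(CC)O[C@@H](C)C(=O)[C@H]1C[C@@H]1C=O | intermediate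
9 | (4R)-4-benzyl-3-[2-(benzyloxy)acetyl]-1,3-oxazolidin-2-one | O=C(COCc1ccccc1)N1[C@H](Cc2ccccc2)COC1=O | starting material
10 | dibutylboron Z-enolate of 9 | CCCCB(CCCC)O/C(=C\OCc1ccccc1)N1[C@H](Cc2ccccc2)COC1=O | intermediate
11 | (4R)-4-benzyl-3-[(2R,3S)-2-(benzyloxy)-3-hydroxy-3-{(1S,2S)-2-[(2S)-2-(triethylsilyloxy)propanoyl]cyclopropyl}propanoyl]-1,3-oxazolidin-2-one | CC[Si](CC)(CC)O[C@@H](C)C(=O)[C@H]1C[C@@H]1[C@H](O)[C@@H](OCc1ccccc1)C(=O)N1[C@H](Cc2ccccc2)COC1=O | intermediate
12 | TBS ether of 11: (4R)-4-benzyl-3-[(2R,3S)-2-(benzyloxy)-3-(tert-butyldimethylsilyloxy)-3-{(1S,2S)-2-[(2S)-2-(triethylsilyloxy)propanoyl]cyclopropyl}propanoyl]-1,3-oxazolidin-2-one | CC[Si](CC)(CC)O[C@@H](C)C(=O)[C@H]1C[C@@H]1[C@H](O[Si](C)(C)C(C)(C)C)[C@@H](OCc1ccccc1)C(=O)N1[C@H](Cc2ccccc2)COC1=O | intermediate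
13 | peroxy acid corresponding to acid 14 | CC[Si](CC)(CC)O[C@@H](C)C(=O)[C@H]1C[C@@H]1[C@H](O[Si](C)(C)C(C)(C)C)[C@@H](OCc1ccccc1)C(=O)OO | intermediate
14 | (2R,3S)-2-(benzyloxy)-3-(tert-butyldimethylsilyloxy)-3-{(1S,2S)-2-[(2S)-2-(triethylsilyloxy)propanoyl]cyclopropyl}propanoic acid | CC[Si](CC)(CC)O[C@@H](C)C(=O)[C@H]1C[C@@H]1[C@H](O[Si](C)(C)C(C)(C)C)[C@@H](OCc1ccccc1)C(=O)O | intermediate
15 | (2R,3S)-3-(tert-butyldimethylsilyloxy)-2-hydroxy-3-{(1S,2S)-2-[(2S)-2-(triethylsilyloxy)propanoyl]cyclopropyl}propanoic acid | CC[Si](CC)(CC)O[C@@H](C)C(=O)[C@H]1C[C@@H]1[C@H](O[Si](C)(C)C(C)(C)C)[C@@H](O)C(=O)O | intermediate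
16 | (2R,3S)-2-(acryloyloxy)-3-(tert-butyldimethylsilyloxy)-3-{(1S,2S)-2-[(2S)-2-(triethylsilyloxy)propanoyl]cyclopropyl}propanoic acid | CC[Si](CC)(CC)O[C@@H](C)C(=O)[C@H]1C[C@@H]1[C@H](O[Si](C)(C)C(C)(C)C)[C@@H](OC(=O)C=C)C(=O)O | intermediate
17 | secondary ozonide (1,2,4-trioxolane) of acrylate 16 | CC[Si](CC)(CC)O[C@@H](C)C(=O)[C@H]1C[C@@H]1[C@H](O[Si](C)(C)C(C)(C)C)[C@@H](OC(=O)C1OCOO1)C(=O)O | intermediate
18 | (2R,3S)-3-(tert-butyldimethylsilyloxy)-2-(2-oxoacetoxy)-3-{(1S,2S)-2-[(2S)-2-(triethylsilyloxy)propanoyl]cyclopropyl}propanoic acid | CC[Si](CC)(CC)O[C@@H](C)C(=O)[C@H]1C[C@@H]1[C@H](O[Si](C)(C)C(C)(C)C)[C@@H](OC(=O)C=O)C(=O)O | intermediate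
19 | vinyltriphenylphosphonium bromide | C=C[P+](c1ccccc1)(c1ccccc1)c1ccccc1.[Br-] | starting material
20 | α-acyloxyalkyl radical at C6, from 18 by loss of CO2 | CC[Si](CC)(CC)O[C@@H](C)C(=O)[C@H]1C[C@@H]1[C@H](O[Si](C)(C)C(C)(C)C)[CH]OC(=O)C=O | intermediate
21 | α-phosphonio radical, adduct of 20 to 19 (C6 now R) | CC[Si](CC)(CC)O[C@@H](C)C(=O)[C@H]1C[C@@H]1[C@H](O[Si](C)(C)C(C)(C)C)[C@@H](C[CH][P+](c1ccccc1)(c1ccccc1)c1ccccc1)OC(=O)C=O | intermediate
22 | phosphonium ylide from reduction of 21 | CC[Si](CC)(CC)O[C@@H](C)C(=O)[C@H]1C[C@@H]1[C@H](O[Si](C)(C)C(C)(C)C)[C@@H](CC=P(c1ccccc1)(c1ccccc1)c1ccccc1)OC(=O)C=O | intermediate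
23 | (6R)-6-[(S)-(tert-butyldimethylsilyloxy){(1S,2S)-2-[(2S)-2-(triethylsilyloxy)propanoyl]cyclopropyl}methyl]-5,6-dihydro-2H-pyran-2-one | CC[Si](CC)(CC)O[C@@H](C)C(=O)[C@H]1C[C@@H]1[C@H](O[Si](C)(C)C(C)(C)C)[C@H]1CC=CC(=O)O1 | intermediate
24 | (6R)-6-[(S)-(tert-butyldimethylsilyloxy){(1S,2S)-2-[(2S)-2-hydroxypropanoyl]cyclopropyl}methyl]-5,6-dihydro-2H-pyran-2-one | C[C@H](O)C(=O)[C@H]1C[C@@H]1[C@H](O[Si](C)(C)C(C)(C)C)[C@H]1CC=CC(=O)O1 | intermediate
25 | 3-(4-methoxyphenyl)prop-2-ynoic acid | COc1ccc(C#CC(=O)O)cc1 | starting material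
26 | (2Z)-3-(4-methoxyphenyl)prop-2-enoic acid | COc1ccc(/C=C\C(=O)O)cc1 | intermediate
27 | (2S)-1-{(1S,2S)-2-[(S)-(tert-butyldimethylsilyloxy)((2R)-6-oxo-3,6-dihydro-2H-pyran-2-yl)methyl]cyclopropyl}-1-oxopropan-2-yl (2Z)-3-(4-methoxyphenyl)prop-2-enoate | COc1ccc(/C=C\C(=O)O[C@@H](C)C(=O)[C@H]2C[C@@H]2[C@H](O[Si](C)(C)C(C)(C)C)[C@H]2CC=CC(=O)O2)cc1 | intermediate
28 | Brevipolide I, (2S)-1-{(1S,2S)-2-[(S)-hydroxy((2R)-6-oxo-3,6-dihydro-2H-pyran-2-yl)methyl]cyclopropyl}-1-oxopropan-2-yl (2Z)-3-(4-methoxyphenyl)prop-2-enoate | COc1ccc(/C=C\C(=O)O[C@@H](C)C(=O)[C@H]2C[C@@H]2[C@H](O)[C@H]2CC=CC(=O)O2)cc1 | target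

**Step count and risks**
Total step count: 16. Longest linear sequence: 14 steps (steps 2 to 13, 15 and 16, from ethyl (S)-lactate).

Steps most likely to fail:

1. Step 12 (Proposed new method). The facial selectivity of the radical addition at C6 may be poor. Single-electron oxidation of the α-acyloxy carboxylate may be slow. The ylide may be protonated or react between molecules before the ring closes. The fallback uses known chemistry, sets out from hydroxy acid 15 and returns at lactone 23. Oxidative decarboxylation of 15 with Pb(OAc)4 in benzene should give (2S)-2-(tert-butyldimethylsilyloxy)-2-{(1S,2S)-2-[(2S)-2-(triethylsilyloxy)propanoyl]cyclopropyl}acetaldehyde F1. Brown allylation with (+)-B-allyldiisopinocampheylborane in Et2O at −78 °C, with a 2-aminoethanol work-up, should then give the anti homoallylic alcohol (2S)-1-{(1S,2S)-2-[(1S,2R)-1-(tert-butyldimethylsilyloxy)-2-hydroxypent-4-en-1-yl]cyclopropyl}-2-(triethylsilyloxy)propan-1-one F2; the reagent is chosen to deliver the C6 R carbinol, the same sense as the Felkin–Anh preference of the α-silyloxy aldehyde, and the aldehyde should react in preference to the ketone. Acylation with acryloyl chloride and i-Pr2NEt gives (1S,2R)-1-(tert-butyldimethylsilyloxy)-1-{(1S,2S)-2-[(2S)-2-(triethylsilyloxy)propanoyl]cyclopropyl}pent-4-en-2-yl prop-2-enoate F3. Ring-closing metathesis with the second-generation Grubbs catalyst RuCl2(=CHPh)(PCy3)(H2IMes) in CH2Cl2 at 40 °C closes the lactone to 23.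

2. Step 4. Tin–lithium exchange may be incomplete on the lithium alkoxide, and the basic cyclopropyllithium may enolise the amide. The fallback sets out from stannane 2 and returns at ketone 7. Iododestannylation of 2 with I2 in CH2Cl2 (retention) gives [(1R,2S)-2-iodocyclopropyl]methanol F4. Protection with 4-methoxybenzyl trichloroacetimidate and a catalytic acid gives (1S,2R)-1-iodo-2-{[(4-methoxybenzyl)oxy]methyl}cyclopropane F5. Iodine–lithium exchange with t-BuLi in Et2O at −78 °C and addition to amide 5 gives (2S)-1-[(1S,2S)-2-{[(4-methoxybenzyl)oxy]methyl}cyclopropyl]-2-(triethylsilyloxy)propan-1-one F6. Oxidative removal of the 4-methoxybenzyl group with DDQ in buffered CH2Cl2–H2O then gives 7.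

3. Step 15. The Z-olefin may isomerise to E through reversible conjugate addition of DMAP to the activated acyl intermediate, and the centre next to the ketone may epimerise. The fallback sets out from alcohol 24 and returns at ester 27, so the Z-olefin is made after the ester bond. Esterification of 24 with alkynoic acid 25 (DCC, catalytic DMAP) gives (2S)-1-{(1S,2S)-2-[(S)-(tert-butyldimethylsilyloxy)((2R)-6-oxo-3,6-dihydro-2H-pyran-2-yl)methyl]cyclopropyl}-1-oxopropan-2-yl 3-(4-methoxyphenyl)prop-2-ynoate F7. Lindlar semi-hydrogenation of F7 (Pd/CaCO3 poisoned with Pb(OAc)2, quinoline, H2) then gives 27.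

**Further compounds**
F1 | step 12 | (2S)-2-(tert-butyldimethylsilyloxy)-2-{(1S,2S)-2-[(2S)-2-(triethylsilyloxy)propanoyl]cyclopropyl}acetaldehyde | CC[Si](CC)(CC)O[C@@H](C)C(=O)[C@H]1C[C@@H]1[C@H](O[Si](C)(C)C(C)(C)C)C=O
F2 | step 12 | (2S)-1-{(1S,2S)-2-[(1S,2R)-1-(tert-butyldimethylsilyloxy)-2-hydroxypent-4-en-1-yl]cyclopropyl}-2-(triethylsilyloxy)propan-1-one | CC[Si](CC)(CC)O[C@@H](C)C(=O)[C@H]1C[C@@H]1[C@H](O[Si](C)(C)C(C)(C)C)[C@H](O)CC=C
F3 | step 12 | (1S,2R)-1-(tert-butyldimethylsilyloxy)-1-{(1S,2S)-2-[(2S)-2-(triethylsilyloxy)propanoyl]cyclopropyl}pent-4-en-2-yl prop-2-enoate | CC[Si](CC)(CC)O[C@@H](C)C(=O)[C@H]1C[C@@H]1[C@H](O[Si](C)(C)C(C)(C)C)[C@H](OC(=O)C=C)CC=C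
F4 | step 4 | [(1R,2S)-2-iodocyclopropyl]methanol | I[C@H]1C[C@@H]1CO
F5 | step 4 | (1S,2R)-1-iodo-2-{[(4-methoxybenzyl)oxy]methyl}cyclopropane | I[C@H]1C[C@@H]1COCc1ccc(OC)cc1
F6 | step 4 | (2S)-1-[(1S,2S)-2-{[(4-methoxybenzyl)oxy]methyl}cyclopropyl]-2-(triethylsilyloxy)propan-1-one | CC[Si](CC)(CC)O[C@@H](C)C(=O)[C@H]1C[C@@H]1COCc1ccc(OC)cc1
F7 | step 15 | (2S)-1-{(1S,2S)-2-[(S)-(tert-butyldimethylsilyloxy)((2R)-6-oxo-3,6-dihydro-2H-pyran-2-yl)methyl]cyclopropyl}-1-oxopropan-2-yl 3-(4-methoxyphenyl)prop-2-ynoate | COc1ccc(C#CC(=O)O[C@@H](C)C(=O)[C@H]2C[C@@H]2[C@H](O[Si](C)(C)C(C)(C)C)[C@H]2CC=CC(=O)O2)cc1
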